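The constants used here come from no measurement; no experiment stands behind them.

I was to read the flask at 15 h, so I asked first how much catalyst stays at work until then.

substrate 0.072 M; free catalyst 0.36 mM; impurity 96 µM; time 15 h

    substrate ⇌ target (K1 = 0.37, k1 = 0.13 min⁻¹)
    target ⇌ isomer of the product B (K2 = 0.59, k2 = 0.019 min⁻¹)
    free catalyst + impurity → spent catalyst (k3 = 35000 M⁻¹ min⁻¹)
    isomer of the product A + free catalyst ⇌ substrate + free catalyst, rate k4*[free catalyst]*[isomer of the product A] forward; the back reaction follows from the equilibrium constant (k4 = 1200 M⁻¹ min⁻¹)
    target + free catalyst ⇌ isomer of the product A + free catalyst, rate k5*[free catalyst]*[target] forward; the back reaction follows from the equilibrium constant (K5 = 2.3, k5 = 56 M⁻¹ min⁻¹)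

1. why nothing more happens at 15 h, or that something still does (it is still moving / no working catalyst is left / forward and back rates have come level / all of the substrate has reacted)
2. how much target there is at 15 h, in percent of the substrate charged
3. how much isomer of the product A there is at 15 h, in percent of the substrate charged

Free catalyst and impurity react one to one, and quickly: in the flask the impurity's half-life against the charged catalyst was 0.0550 min. That was far shorter than the run, and the impurity charge was smaller than the catalyst charge, so I took step 3 as finished and the impurity as the limiting reagent, which left a surviving catalyst of charge minus impurity, 0.264 mM. From this I made the quantity I carried, the turnover half-life τ, which is ln(2) over k4 times the surviving catalyst: the half-life of isomer of the product A on its way to substrate, forward rate alone. In the flask τ came to 2.19 min, longer than the impurity's half-life.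

The neighbour flask was charged with 9.0 × 10⁻⁵ M of free catalyst, less than its impurity. There the subtraction left no catalyst and 6.00 µM of impurity, 6.25 % of its charge. The neighbour's catalyst began with a half-life against the impurity of 0.206 min, shorter than the 6.42 min that τ gave with its charged catalyst. I therefore expected little isomer of the product A there.

In the flask τ was short against the run, and so was the half-life of target by step 2, 0.608 h. The constants around the loop multiply to one, so I expected level rates, with substrate, target, isomer of the product A and isomer of the product B standing as one to K1 to K1·K5 to K1·K2. That gave 15.2 % target and 34.9 % isomer of the product A.

The forecast said that forward and back rates have come level, with 15.17 % target and 34.89 % isomer of the product A, “so the system is at equilibrium”.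

In the flask forward and back rates have come level, with 15.2 % target and 34.9 % isomer of the product A, and 73 % of its catalyst could still turn over at the end, against 73.3 % by my subtraction. At 15.0 h τ, the half-life of isomer of the product A on its path to substrate, forward rate alone, read 2.2 min in the flask, short against the run. The neighbour flask ended with free catalyst at 0 % of its charge, 6.2 % of its impurity left, and 6.53 % isomer of the product A.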